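The south run slows down: G falls at a first-order rate of 0.109 h⁻¹ over the first 2.50 h, but at 0.0470 h⁻¹ between 12.0 h and 30.0 h, which is less. The flask asked about is this same south flask, followed further, and two chemists dispute what its tail will do.

all flasks: G 0.10 M
- south: Q 1.2 equiv; D 0.80 equiv; the very flask that is asked about, followed so far
- flask: Q 1.20 equiv; D 0.800 equiv; time 3.0 d

south run (percent of the G charged)

| time / h | G / % | J / % |
|---|---|---|
| 2.50 | 76.2 | 23.0 |
| 5.00 | 60.1 | 38.0 |
| 12.0 | 37.3 | 62.8 |
| 30.0 | 16.0 | 84.2 |

(scatter of a reading: 0.5 percentage points)

1. part of the G that has reacted at 3.0 d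
2. share of the unused Q that is free and not bound as E, at 3.0 d

The first chemist says that Q now stands in excess, so the decay is pseudo-first-order and the late slope can simply be carried on. From 16.0% at 30.0 h, that leaves G at 2.22% and gives c = 97.8%.

The second chemist says that one Q goes with each G, so in fractions of the G charge, unused Q equals g + s, where s = 0.200 is the excess. The logarithm of the ratio Q/G then grows in step with time. Its growth gives a pair constant κ of 0.105 h⁻¹ from the reading at 30.0 h, and 0.105 h⁻¹ from the reading at 5.00 h.

From κ comes the tail half-life, 33.1 h: the natural logarithm of two divided by κ and by the size of s, which is the time in which the scarcer partner halves once the other stands at the excess. Its rate, 0.0210 h⁻¹, is lower than the late slope.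

I side with the second chemist: my own reckoning leaves G at 4.52%, so c = 95.5%. For fr, the readings offer me no ground.

The forecast takes the second side, with c = 95.4% and fr = 80%, judging that “Binding is therefore probably weak”.

The flask gives c = 95.0% and fr = 89.8%.

    G + Q → J + Z (k = 0.0174 M⁻¹ min⁻¹)
    Q + Z ⇌ E, settled at all times (K = 9.10 M⁻¹)
    D + Z → L (k = 0.633 M⁻¹ min⁻¹)

The second view stands, and the first keeps its pseudo-first-order form in the tail, where g lies below s, though at the lower rate 0.0210 h⁻¹ and not at the late slope: G is down to 5.0% at 3.0 d, a quarter of s. A neighbour flask, charged with 0.300 equiv of Q, has Q as limiting reagent, with a reckoned tail half-life of 9.45 h; at 3.0 d that neighbour holds Q at 0.367% of its charge and G at 70.1%. The south flask, with its 33.1 h, has not come to rest at 3.0 d. By 30.0 d, c reaches >99.9%, Q falls from 18.7% to 14.4% of its charge, and the free share of unused Q falls from 89.8% to 86.4%.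

The earlier runs and the new flask were generated by integration on assumed constants; the scatter is artificial.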